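3 questions stood before me on this flask, and I reckoned the first by counting turnovers.

| flask | solid substrate | reagent | free catalyst | remark | time |
|---|---|---|---|---|---|
| alder | 6.7 mM | 10 mM | 10 µM | run made earlier |  |
| ash | 15 mM | 10 mM | 10 µM | run made earlier |  |
| flask | 10 mM | 10.0 mM | 10 µM |  | 6.0 h |

| run | time / h | target / % | solid substrate / % |
|---|---|---|---|
| alder | 0.833 | 0.3 | 96.9 |
| alder | 2.00 | 2.3 | 93.0 |
| alder | 4.00 | 7.1 | 87.9 |
| alder | 6.00 | 11.8 | 82.6 |
| ash | 0.500 | 0 | 99.6 |
| ash | 1.00 | 0.4 | 98.7 |
| ash | 2.50 | 1.6 | 96.2 |
| ash | 6.00 | 5.6 | 92.5 |

(each reading ± 0.3 percentage points)

* how much target there is at 6.0 h, in percent of the solid substrate charged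
* the change that raises the amount of target at 6.0 h, in percent of the solid substrate charged most ("none" if none brings more than 2 percentage points) (west / south-west / north-west / north / none)
* amount of target at 6.0 h, in percent of the solid substrate charged, after north

- west: doubling the amount of reagent, all else as stated
- south-west: doubling the amount of free catalyst, all else as stated
- north-west: doubling the dissolution coefficient of the solid substrate, all else as stated
- north: doubling the solubility of the solid substrate, all else as stated

- a species is counted by the solid substrate in it: one spent catalyst counts as two
- given per volume of solution although it is solid: solid substrate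
- on the list of suspects stand: starting material + free catalyst -> catalyst intermediate A; reagent + catalyst intermediate B -> catalyst intermediate C; catalyst intermediate D -> free catalyst + target; solid substrate <-> starting material; catalyst intermediate C -> catalyst intermediate D; 2 catalyst intermediate B -> spent catalyst; catalyst intermediate A <-> catalyst intermediate B
- at the start none of the solid substrate is in solution

I laid alder beside ash, two runs with the same reagent and free catalyst but different solid substrate charges. At 6.00 h, alder read 11.8% of target and ash 5.6%, so ash looked the poorer run. In concentration, however, alder held 0.791 mM and ash 0.840 mM, and the solid lost was 1.17 mM in alder and 1.12 mM in ash. The two ended at different percentages because a similar amount of target was divided by different charges, while 82.6% and 92.5% of the solid still stood.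

So I counted. Alder's 79.1 and ash's 84.0 average 81.5, the target made by that time per free catalyst charged, or turnover number. The flask has the same free catalyst and reagent, so with 10 mM of solid I committed to 8.15% of target.

The forecast gave 8.1%, about the same as mine, named north as the best change and put the target after it at 14%. Its ground was "So dissolution does not depend on solid loading".

The flask gave 7.79%, which is 77.9 turns against the 81.5 I carried. The change north gained most, 5.5 percentage points, and reached 13.3%. For the forecast's 8.1% to stand 5 points off, the charge or the time would have had to change: the answer to the first question moved that far at 6.09 mM of solid substrate, the nearest such charge below the present one, or at 9.07 h, the nearest such time above it.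

    starting material + free catalyst → catalyst intermediate A (k = 57000 /M/h)
    reagent + catalyst intermediate B → catalyst intermediate C (k = 17000 /M/h)
    catalyst intermediate D → free catalyst + target (k = 410 /h)
    solid substrate ⇌ starting material, rate k4*(cs4 - [starting material]) while solid is left; crystals form when [starting material] > cs4 (solubility = 1.10 mM, k = 0.240 /h)
    catalyst intermediate C → catalyst intermediate D (k = 450 /h)
    2 catalyst intermediate B → spent catalyst (k = 38000 /M/h)
    catalyst intermediate A ⇌ catalyst intermediate B (K = 2.20, k = 34000 /h)

In the neighbour flask with 4.0 mM of solid substrate, 81.5 turns give 20.4% of target. The computed neighbour gave 19.5%, with 70.8% of its solid still standing.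

The numbers in the tables were computed with constants of no real substance; noise was put on by code.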